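**Retrosynthetic overview**

1. Scaposin is 5,7,3'-trihydroxy-6,8,4',5'-tetramethoxyflavone. The C8 methoxy group is removed first (C8–O from Elbs oxidation para to a free 5-hydroxyl, then O-methylation) and the three hydroxyls are masked as benzyl ethers, which leads back to a 5,7,3'-tribenzyl flavone with hydrogen on C8.
2. Ring C is then cut at O1–C8a, C4a–C4 and O1–C2 into a ring-A aryne (triple bond C4a≡C8a, released from an ortho-silylaryl triflate) and an arylpropiolic acid that brings ring B, C2, C3, C4 and O1.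
3. Feature on which this rests: in ring A the neighbouring carbons C8a and C4a bear O1 and the acyl carbon C4, and while C8 is still hydrogen the oxygen on C5 is the one substituent next to the C4a≡C8a bond, so it alone fixes which end takes the oxygen.
4. The silyl triflate comes from methyl 3,5-dihydroxy-4-methoxybenzoate through the symmetric phenol (Baeyer–Villiger), ortho-bromination, retro-Brook silyl shift and triflation; the acid comes from 3-hydroxy-4,5-dimethoxybenzaldehyde by Corey–Fuchs homologation and carboxylation.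
5. Ring order: rings A and B are bought as benzenes; ring C is the only ring built, in the aryne step.

Key step: step 11

Remark: flavone numbering is used for all flavone intermediates (O1, C2 to C8a for rings C and A, primed numbers for ring B); both starting materials are assumed to be purchasable.

**Route**

Step 1
Reactants: 1 methyl 3,5-dihydroxy-4-methoxybenzoate
Product: 2 methyl 3,5-bis(benzyloxy)-4-methoxybenzoate
Conditions: BnBr (2.4 equiv), K2CO3, DMF, 60 °C
Reagents that add atoms: benzyl bromide, BrCc1ccccc1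
Why: Williamson ether synthesis, in which the two phenoxides formed with K2CO3 displace bromide from benzyl bromide while the methyl ester is untouched.

Step 2
Reactants: 2 methyl 3,5-bis(benzyloxy)-4-methoxybenzoate
Product: 3 [3,5-bis(benzyloxy)-4-methoxyphenyl]methanol
Conditions: LiAlH4, THF, 0 °C; aqueous NaOH work-up
Reagents that add atoms: none
Why: Hydride reduction of an aryl ester to the benzylic alcohol with LiAlH4 is general and leaves aryl ethers alone.

Step 3
Reactants: 3 [3,5-bis(benzyloxy)-4-methoxyphenyl]methanol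
Product: 4 3,5-bis(benzyloxy)-4-methoxybenzaldehyde
Conditions: MnO2 (excess), CH2Cl2, rt
Reagents that add atoms: none
Why: MnO2 oxidation is selective for benzylic alcohols and stops at the aldehyde.

Step 4
Reactants: 4 3,5-bis(benzyloxy)-4-methoxybenzaldehyde
Product: 6 3,5-bis(benzyloxy)-4-methoxyphenol, via aryl formate 5 (not isolated)
Conditions: mCPBA, CH2Cl2, rt; then K2CO3 (cat.), MeOH, rt
Reagents that add atoms: 3-chloroperoxybenzoic acid (mCPBA), OOC(=O)c1cccc(Cl)c1
Why: Baeyer–Villiger oxidation, in which the electron-rich aryl group with its para-methoxy substituent migrates in preference to hydrogen to give formate 5, which base-catalysed methanolysis cleaves to the phenol.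

Step 5
Reactants: 6 3,5-bis(benzyloxy)-4-methoxyphenol
Product: 7 3,5-bis(benzyloxy)-2-bromo-4-methoxyphenol
Conditions: NBS (1.0 equiv), CH2Cl2, −20 °C to 0 °C
Reagents that add atoms: N-bromosuccinimide, O=C1CCC(=O)N1Br
Why: Electrophilic aromatic bromination, for which the para position of the phenol is blocked and the two ortho positions are equivalent by symmetry, so one equivalent of NBS at low temperature should stop at a single monobromide.

Step 6
Reactants: 7 3,5-bis(benzyloxy)-2-bromo-4-methoxyphenol
Product: 8 [3,5-bis(benzyloxy)-2-bromo-4-methoxyphenoxy]trimethylsilane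
Conditions: HMDS, THF, 70 °C; volatiles removed in vacuo
Reagents that add atoms: hexamethyldisilazane, C[Si](C)(C)N[Si](C)(C)C
Why: O-Silylation of the phenol with HMDS gives only ammonia as by-product, so the moisture-sensitive silyl ether can be used directly after evaporation.

Step 7
Reactants: 8 [3,5-bis(benzyloxy)-2-bromo-4-methoxyphenoxy]trimethylsilane
Product: 11 3,5-bis(benzyloxy)-4-methoxy-2-(trimethylsilyl)phenyl trifluoromethanesulfonate, via aryllithium 9 (not isolated), via lithium silylphenoxide 10 (not isolated)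
Conditions: n-BuLi (1.1 equiv), THF, −78 °C; then Tf2O, −78 °C to 0 °C
Reagents that add atoms: trifluoromethanesulfonic anhydride, O=S(=O)(OS(=O)(=O)C(F)(F)F)C(F)(F)F
Why: Bromine–lithium exchange at −78 °C is faster than attack on the benzyl ethers, aryllithium 9 takes the silyl group from the neighbouring oxygen in a retro-Brook 1,3-shift from oxygen to carbon to give phenoxide 10, and Tf2O traps this as the triflate.

Step 8
Reactants: 12 3-hydroxy-4,5-dimethoxybenzaldehyde
Product: 13 3-(benzyloxy)-4,5-dimethoxybenzaldehyde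
Conditions: BnBr (1.2 equiv), K2CO3, DMF, 60 °C
Reagents that add atoms: benzyl bromide, BrCc1ccccc1
Why: Williamson ether synthesis on the single phenol, with the aldehyde inert to carbonate and benzyl bromide.

Step 9
Reactants: 13 3-(benzyloxy)-4,5-dimethoxybenzaldehyde
Product: 14 1-(benzyloxy)-5-(2,2-dibromoethenyl)-2,3-dimethoxybenzene
Conditions: CBr4, PPh3, CH2Cl2, 0 °C
Reagents that add atoms: carbon tetrabromide, BrC(Br)(Br)Br
Why: First stage of the Corey–Fuchs reaction, in which the ylide Ph3P=CBr2 formed from CBr4 and PPh3 undergoes Wittig olefination of the aldehyde.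

Step 10
Reactants: 14 1-(benzyloxy)-5-(2,2-dibromoethenyl)-2,3-dimethoxybenzene
Product: 17 3-[3-(benzyloxy)-4,5-dimethoxyphenyl]prop-2-ynoic acid, via lithium acetylide 15 (not isolated), via lithium propiolate 16 (not isolated)
Conditions: n-BuLi (2.2 equiv), THF, −78 °C; CO2, −78 °C to rt; then aqueous HCl, 0 °C
Reagents that add atoms: carbon dioxide, O=C=O
Why: Second stage of the Corey–Fuchs reaction, in which n-BuLi eliminates HBr and exchanges the remaining bromine to give acetylide 15, which CO2 carboxylates to 16 before cold acidification frees the acid.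

Step 11
Reactants: 11 3,5-bis(benzyloxy)-4-methoxy-2-(trimethylsilyl)phenyl trifluoromethanesulfonate; 17 3-[3-(benzyloxy)-4,5-dimethoxyphenyl]prop-2-ynoic acid
Product: 20 5,7-bis(benzyloxy)-2-[3-(benzyloxy)-4,5-dimethoxyphenyl]-6-methoxy-4H-chromen-4-one, via aryne 18 (not isolated), via ynone phenoxide 19 (not isolated)
Conditions: 11 (1.5 equiv), CsF (4 equiv), THF, 125 °C, sealed tube
Reagents that add atoms: none
Why: Fluoride strips the trimethylsilyl group of 11 and triflate leaves to give aryne 18; the caesium carboxylate of 17 adds through oxygen to C8a, the aryl anion formed at C4a attacks the ester carbonyl through a four-membered alkoxide that opens to ynone phenoxide 19, and the phenoxide adds to the ynone β-carbon C2, after which the proton of the acid ends on C3. This is the known formal insertion of arynes into the C–O bond of carboxylic acids (an aryne counterpart of the anionic Fries shift), which with arylpropiolic acids runs on to flavones. Ring C, the only ring closed, forms by 6-endo-dig oxa-Michael addition, which the aprotic medium should favour over 5-exo-dig closure to an aurone. No stereocentre is formed. The step needs the oxygen on C8a and the acyl carbon on C4a and not the reverse; the benzyloxy group on C5 is the only substituent beside the triple bond, its inductive pull makes C8a the flatter and more electrophilic carbon and steadies the anion at C4a, it outweighs the weak effects of the remote C6 and C7 oxygens, and C8a with hydrogen beside it is also the less hindered end.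

Step 12
Reactants: 20 5,7-bis(benzyloxy)-2-[3-(benzyloxy)-4,5-dimethoxyphenyl]-6-methoxy-4H-chromen-4-one
Product: 21 7-(benzyloxy)-2-[3-(benzyloxy)-4,5-dimethoxyphenyl]-5-hydroxy-6-methoxy-4H-chromen-4-one
Conditions: MgBr2·OEt2 (3 equiv), toluene/Et2O, 80 °C; then aqueous HCl
Reagents that add atoms: none
Why: Chelation-controlled ether cleavage, in which magnesium binds between the C4 carbonyl oxygen and the C5 ether oxygen so that bromide removes only the benzyl group on O5, while the benzyl ethers on O7 and O3' and all methyl ethers lack this activation.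

Step 13
Reactants: 21 7-(benzyloxy)-2-[3-(benzyloxy)-4,5-dimethoxyphenyl]-5-hydroxy-6-methoxy-4H-chromen-4-one
Product: 23 7-(benzyloxy)-2-[3-(benzyloxy)-4,5-dimethoxyphenyl]-5,8-dihydroxy-6-methoxy-4H-chromen-4-one, via aryl sulfate 22 (not isolated)
Conditions: K2S2O8, aqueous KOH, pyridine, 0 °C to rt; then aqueous HCl, 90 °C, under N2
Reagents that add atoms: potassium peroxodisulfate, [K+].[K+].[O-]S(=O)(=O)OOS(=O)(=O)[O-]
Why: Elbs persulfate oxidation, in which the 5-phenoxide is attacked by peroxodisulfate at the para carbon C8 (the only free position of ring A) to give aryl sulfate 22, whose acid hydrolysis gives the quinol, as in the classical conversion of 5-hydroxyflavones into 5,8-dihydroxyflavones.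

Step 14
Reactants: 23 7-(benzyloxy)-2-[3-(benzyloxy)-4,5-dimethoxyphenyl]-5,8-dihydroxy-6-methoxy-4H-chromen-4-one
Product: 24 7-(benzyloxy)-2-[3-(benzyloxy)-4,5-dimethoxyphenyl]-5-hydroxy-6,8-dimethoxy-4H-chromen-4-one
Conditions: Me2SO4 (1.05 equiv), K2CO3, acetone, reflux
Reagents that add atoms: dimethyl sulfate, COS(=O)(=O)OC
Why: Selective Williamson methylation, since the 5-hydroxyl is held in a hydrogen bond to the C4 carbonyl and is far less nucleophilic, so one equivalent of dimethyl sulfate should alkylate only the free 8-hydroxyl.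

Step 15
Reactants: 24 7-(benzyloxy)-2-[3-(benzyloxy)-4,5-dimethoxyphenyl]-5-hydroxy-6,8-dimethoxy-4H-chromen-4-one
Product: 25 scaposin (5,7-dihydroxy-2-(3-hydroxy-4,5-dimethoxyphenyl)-6,8-dimethoxy-4H-chromen-4-one)
Conditions: H2 (1 atm), 10% Pd/C, EtOAc/MeOH, rt
Reagents that add atoms: none
Why: Catalytic hydrogenolysis of the two benzyl ethers over Pd/C at ambient pressure, conditions under which the C2–C3 double bond of a flavone and the aryl methyl ethers are normally kept.

**Compound list**

1 | methyl 3,5-dihydroxy-4-methoxybenzoate | COC(=O)c1cc(O)c(OC)c(O)c1 | starting material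
2 | methyl 3,5-bis(benzyloxy)-4-methoxybenzoate | COC(=O)c1cc(OCc2ccccc2)c(OC)c(OCc2ccccc2)c1 | intermediate
3 | [3,5-bis(benzyloxy)-4-methoxyphenyl]methanol | OCc1cc(OCc2ccccc2)c(OC)c(OCc2ccccc2)c1 | intermediate
4 | 3,5-bis(benzyloxy)-4-methoxybenzaldehyde | O=Cc1cc(OCc2ccccc2)c(OC)c(OCc2ccccc2)c1 | intermediate
5 | 3,5-bis(benzyloxy)-4-methoxyphenyl formate | O=COc1cc(OCc2ccccc2)c(OC)c(OCc2ccccc2)c1 | intermediate
6 | 3,5-bis(benzyloxy)-4-methoxyphenol | Oc1cc(OCc2ccccc2)c(OC)c(OCc2ccccc2)c1 | intermediate
7 | 3,5-bis(benzyloxy)-2-bromo-4-methoxyphenol | Oc1cc(OCc2ccccc2)c(OC)c(OCc2ccccc2)c1Br | intermediate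
8 | [3,5-bis(benzyloxy)-2-bromo-4-methoxyphenoxy]trimethylsilane | C[Si](C)(C)Oc1cc(OCc2ccccc2)c(OC)c(OCc2ccccc2)c1Br | intermediate
9 | [2,4-bis(benzyloxy)-3-methoxy-6-(trimethylsilyloxy)phenyl]lithium | [Li]c1c(O[Si](C)(C)C)cc(OCc2ccccc2)c(OC)c1OCc1ccccc1 | intermediate
10 | lithium 3,5-bis(benzyloxy)-4-methoxy-2-(trimethylsilyl)phenolate | [Li+].[O-]c1cc(OCc2ccccc2)c(OC)c(OCc2ccccc2)c1[Si](C)(C)C | intermediate
11 | 3,5-bis(benzyloxy)-4-methoxy-2-(trimethylsilyl)phenyl trifluoromethanesulfonate | C[Si](C)(C)c1c(OS(=O)(=O)C(F)(F)F)cc(OCc2ccccc2)c(OC)c1OCc1ccccc1 | intermediate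
12 | 3-hydroxy-4,5-dimethoxybenzaldehyde | COc1cc(C=O)cc(O)c1OC | starting material
13 | 3-(benzyloxy)-4,5-dimethoxybenzaldehyde | COc1cc(C=O)cc(OCc2ccccc2)c1OC | intermediate
14 | 1-(benzyloxy)-5-(2,2-dibromoethenyl)-2,3-dimethoxybenzene | COc1cc(C=C(Br)Br)cc(OCc2ccccc2)c1OC | intermediate
15 | {[3-(benzyloxy)-4,5-dimethoxyphenyl]ethynyl}lithium | [Li]C#Cc1cc(OCc2ccccc2)c(OC)c(OC)c1 | intermediate
16 | lithium 3-[3-(benzyloxy)-4,5-dimethoxyphenyl]prop-2-ynoate | [Li+].[O-]C(=O)C#Cc1cc(OCc2ccccc2)c(OC)c(OC)c1 | intermediate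
17 | 3-[3-(benzyloxy)-4,5-dimethoxyphenyl]prop-2-ynoic acid | OC(=O)C#Cc1cc(OCc2ccccc2)c(OC)c(OC)c1 | intermediate
18 | 3,5-bis(benzyloxy)-4-methoxybenzyne (1,2-didehydrobenzene, triple bond C1–C2) | C1#CC(OCc2ccccc2)=C(OC)C(OCc2ccccc2)=C1 | intermediate
19 | caesium 3,5-bis(benzyloxy)-2-{3-[3-(benzyloxy)-4,5-dimethoxyphenyl]prop-2-ynoyl}-4-methoxyphenolate | [Cs+].[O-]c1cc(OCc2ccccc2)c(OC)c(OCc2ccccc2)c1C(=O)C#Cc1cc(OCc2ccccc2)c(OC)c(OC)c1 | intermediate
20 | 5,7-bis(benzyloxy)-2-[3-(benzyloxy)-4,5-dimethoxyphenyl]-6-methoxy-4H-chromen-4-one | COc1cc(-c2cc(=O)c3c(OCc4ccccc4)c(OC)c(OCc4ccccc4)cc3o2)cc(OCc2ccccc2)c1OC | intermediate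
21 | 7-(benzyloxy)-2-[3-(benzyloxy)-4,5-dimethoxyphenyl]-5-hydroxy-6-methoxy-4H-chromen-4-one | COc1cc(-c2cc(=O)c3c(O)c(OC)c(OCc4ccccc4)cc3o2)cc(OCc2ccccc2)c1OC | intermediate
22 | potassium 7-(benzyloxy)-2-[3-(benzyloxy)-4,5-dimethoxyphenyl]-5-hydroxy-6-methoxy-4-oxo-4H-chromen-8-yl sulfate | [K+].COc1cc(-c2cc(=O)c3c(O)c(OC)c(OCc4ccccc4)c(OS(=O)(=O)[O-])c3o2)cc(OCc2ccccc2)c1OC | intermediate
23 | 7-(benzyloxy)-2-[3-(benzyloxy)-4,5-dimethoxyphenyl]-5,8-dihydroxy-6-methoxy-4H-chromen-4-one | COc1cc(-c2cc(=O)c3c(O)c(OC)c(OCc4ccccc4)c(O)c3o2)cc(OCc2ccccc2)c1OC | intermediate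
24 | 7-(benzyloxy)-2-[3-(benzyloxy)-4,5-dimethoxyphenyl]-5-hydroxy-6,8-dimethoxy-4H-chromen-4-one | COc1cc(-c2cc(=O)c3c(O)c(OC)c(OCc4ccccc4)c(OC)c3o2)cc(OCc2ccccc2)c1OC | intermediate
25 | scaposin, 5,7-dihydroxy-2-(3-hydroxy-4,5-dimethoxyphenyl)-6,8-dimethoxy-4H-chromen-4-one | COc1cc(-c2cc(=O)c3c(O)c(OC)c(O)c(OC)c3o2)cc(O)c1OC | target

**Step count**

Total: 15 steps. Longest linear sequence: 12 steps (steps 1 to 7, then 11 to 15); the acid branch (steps 8 to 10) joins at step 11.

**Steps most likely to fail**

Step 11. Several processes can divert the aryne step: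
- the aryl anion at C4a may be protonated before the acyl shift, which stops at simple O-arylation of the acid;
- the anion may add to the alkyne instead of the carbonyl, which closes a coumarin;
- the propiolate may lose CO2 at 125 °C;
- the phenoxide may close 5-exo-dig to an aurone.

Fallback (carbonylative annulation), setting out from 6 and 14 and coming back at 20: phenol 6 is iodinated with N-iodosuccinimide (CH2Cl2, 0 °C) to 3,5-bis(benzyloxy)-2-iodo-4-methoxyphenol F1. Dibromoalkene 14 is treated with n-BuLi (THF, −78 °C) and quenched with aqueous NH4Cl to give 1-(benzyloxy)-5-ethynyl-2,3-dimethoxybenzene F2. The two are joined by palladium-catalysed carbonylative Sonogashira coupling (PdCl2(PPh3)2, CO, Et2NH, 120 °C), and the ortho-hydroxyaryl ynone so formed should close under the amine to flavone 20.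

Step 13. The persulfate may be used up unproductively so that conversion stays low, the lipophilic flavone may not dissolve in aqueous alkali, hydroxide may open the pyranone ring, and the quinol may be oxidised by air to the 5,8-quinone. Fallback (halogenation then copper-mediated methoxylation), setting out from 21 and coming back at 24: NBS (1 equiv, DMF, 0 °C) should brominate 21 para to the 5-hydroxyl to give 7-(benzyloxy)-2-[3-(benzyloxy)-4,5-dimethoxyphenyl]-8-bromo-5-hydroxy-6-methoxy-4H-chromen-4-one F3. Ullmann-type methoxylation of F3 (NaOMe, CuBr, DMF/MeOH, 110 °C) then gives 24 directly, so step 14 is also bypassed.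

Step 12. Site selectivity of the ether cleavage may be lost, with the benzyl groups on O7 or O3' also removed, or the cleavage at O5 may stay incomplete. Fallback (global deprotection and selective reprotection), setting out from 20 and coming back at 21: hydrogenolysis of 20 (H2, Pd/C, EtOAc/MeOH) removes all three benzyl groups to give 5,7-dihydroxy-2-(3-hydroxy-4,5-dimethoxyphenyl)-6-methoxy-4H-chromen-4-one F4. Benzylation with two equivalents of BnBr (K2CO3, acetone, reflux) should then take only the unchelated 7- and 3'-hydroxyls and leave the hydrogen-bonded 5-hydroxyl free, which gives 21.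

**Further compounds**

F1 | step 11 | 3,5-bis(benzyloxy)-2-iodo-4-methoxyphenol | Oc1cc(OCc2ccccc2)c(OC)c(OCc2ccccc2)c1I
F2 | step 11 | 1-(benzyloxy)-5-ethynyl-2,3-dimethoxybenzene | C#Cc1cc(OCc2ccccc2)c(OC)c(OC)c1
F3 | step 13 | 7-(benzyloxy)-2-[3-(benzyloxy)-4,5-dimethoxyphenyl]-8-bromo-5-hydroxy-6-methoxy-4H-chromen-4-one | COc1cc(-c2cc(=O)c3c(O)c(OC)c(OCc4ccccc4)c(Br)c3o2)cc(OCc2ccccc2)c1OC
F4 | step 12 | 5,7-dihydroxy-2-(3-hydroxy-4,5-dimethoxyphenyl)-6-methoxy-4H-chromen-4-one | COc1cc(-c2cc(=O)c3c(O)c(OC)c(O)cc3o2)cc(O)c1OC
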